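The numbers in the tables stem from a simulated flask for an exercise, and the scatter is random.

- Percent of the solid substrate charged is my unit, so that Friday's flask and Wednesday's run can be laid side by side. The decision is what to do with Friday's flask at the time asked: leave it, add catalyst or heat it.

the same everywhere: catalyst 0.80 mM
- Friday's: solid substrate 0.40 M; temperature 60 °C; the very flask that is asked about, followed so far
- Wednesday's: solid substrate 0.60 M; temperature 55 °C; run made earlier
- flask: solid substrate 0.40 M; temperature 60 °C; time 3.0 d

Friday's run (percent of the solid substrate charged): time / h: target / % = 6.00: 35.5; 12.0: 66.2; 20.0: 62.3; 25.0: 59.3; 30.0: 58.3; 40.0: 59.6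

Wednesday's run (percent of the solid substrate charged): time / d: target / % = 0.167: 15.7; 0.500: 38.6; 0.833: 65.6; 1.25: 70.6; 1.67: 68.4; 2.50: 64.1; 3.00: 64.0

(each reading ± 1 percentage point)

- additions leave the volume as it is
- at the start none of the solid substrate is in solution
- a reading or a percentage of target counts all its forms, free or not

- north-west: change nothing and wait 3.0 d more
- north: at 3.0 d add catalyst, 100 % of the amount charged, then wait 3.0 d
- west: at 3.0 d raise the temperature by 25 K, then wait 3.0 d

1. target, in percent of the solid substrate first charged, at 3.0 d
2. which option adds most target ("none" when 2 percentage points or less is all one gets) (north-west / north / west / none)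
3. target present, in percent of the solid substrate first charged, after north-west
4. target present, in percent of the solid substrate first charged, after west

- I replace the end of Friday's curve by the mean of its readings from 25.0 h to 40.0 h, which is 59.1 % with an error of 0.58 percentage points.
- Between those two times Friday's readings move 0.3 points, inside the scatter of 1 point, so I expect that mean at 3.0 d as well, and after north-west too.
- Friday's flask then holds 40.9 % of its charge in other forms. I call this the reserve, the charge minus the flat mean, and on this flask an option pays by bringing part of it back.
- Friday's flask read 66.2 % at 12.0 h, which is 7.1 points above the mean, so some of the reserve was once target. A fall that stops looks like a balance (thermodynamic control), so I expect added catalyst to leave Friday's flask where it stands.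
- Wednesday's reserve, from its readings at 2.50 d and 3.00 d, is 36.0 %, but that run differs in charge and in temperature together. I therefore leave the sign of heating open and make west the next run.
- The forecast gives 59 % now and 59 % after north-west, which agrees with my mean. It puts west at 38 % (range 22 % to 55 %) and names none as best, reading that “The lower plateau at higher temperature suggests exothermic formation”.
- Friday's flask gives 59.1 % at 3.0 d and 59.1 % after north-west. North adds 0 points, and west reaches 82.3 %, a gain of 23 points, so the best option is west.

    starting material ⇌ other conformer (K = 0.588, k = 0.144 h⁻¹, Ea = 111 kJ mol⁻¹, ΔH = −12.0 kJ mol⁻¹)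
    starting material + catalyst → catalyst + target (k = 1640 L mol⁻¹ h⁻¹, Ea = 42.0 kJ mol⁻¹)
    catalyst + other conformer → catalyst + isomer of the product A (k = 1540 L mol⁻¹ h⁻¹, Ea = 46.0 kJ mol⁻¹)
    crystals ⇌ target, rate k4*(cs4 - [target]) while solid is left; crystals form when [target] > cs4 (solubility = 0.240 M, k = 13.6 h⁻¹)
    target ⇌ isomer of the product B (K = 0.549, k = 0.0913 h⁻¹, Ea = 102 kJ mol⁻¹, ΔH = −50.0 kJ mol⁻¹)
    solid substrate ⇌ starting material, rate k6*(cs6 - [starting material]) while solid is left; crystals form when [starting material] > cs6 (solubility = 28.0 mM, k = 6.35 h⁻¹)
    (constants at 60 °C)

- The main reason for Friday's reserve is the turning of target into isomer of the product B, both ways: without that step Friday's flask reads 91.6 % at 3.0 d, and part of the reason for west's gain is that isomer of the product B goes back into target: the heated flask without that undoing gains −0.24 points. Friday's reserve held 32.5 % of isomer of the product B and 8.39 % of isomer of the product A, and west returned 56.7 % of that reserve. The neighbour flask kept at 45 °C has a larger reserve than Friday's, 45.0 % of its charge, with isomer of the product B at 41.9 %.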